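A small charge of initiator, 80 mM in green, is less than the 250 mM in teal, and I want to know what that does to the length of the chains.

| flask | free monomer | protic impurity | initiator | remark | time |
|---|---|---|---|---|---|
| spring | 0.80 M | 0.24 M | 53 mM | run made earlier |  |
| summer | 0.80 M | 0.24 M | 220 mM | run made earlier |  |
| green | 0.80 M | 0.240 M | 80 mM |  | 20 min |
| teal | 0.80 M | 0.240 M | 250 mM |  | 20 min |

| run | time / min | monomer in chains / % | free monomer / % |
|---|---|---|---|
| spring | 1.33 | 27 | 49 |
| spring | 4.00 | 40 | 28 |
| spring | 8.00 | 54 | 17 |
| spring | 10.0 | 53 | 15 |
| spring | 15.0 | 60 | 18 |
| spring | 20.0 | 58 | 14 |
| summer | 3.00 | 63 | 9 |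
| summer | 6.00 | 72 | 5 |
| summer | 10.0 | 67 | 3 |
| summer | 12.0 | 68 | 2 |
| summer | 15.0 | 70 | 4 |
| summer | 20.0 | 72 | 0 |

(scatter of a reading: 2 percentage points)

- the average divides the monomer in chains by the number of chains begun, living and dead together
- the earlier runs were read with a standard deviation of 2 percentage points
- the earlier runs do not show the number of chains; that part of a forecast is a guess

1. which of the two ends with the longer chains by the average number of monomer units in a chain (chains begun, living or dead) ("neither" if they lie within 10%) (green / teal / neither)
2. average number of monomer units in a chain (chains begun, living or dead) at the end, green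
3. average number of monomer units in a chain (chains begun, living or dead) at the end, teal

From the earlier runs I build a ladder, fastest step first.

1. Side loss. At 3.00 min the summer run already misses 28.0% of the charge, and at 20.0 min it misses 28.0%. That is 0.224 M of monomer, near the 0.240 M of protic impurity.

2. Growth. Free monomer falls by 1.05 powers of ten by 3.00 min in the summer run, but by 0.553 by 4.00 min in the spring run.

3. Stall. The spring run reads 15% free monomer at 10.0 min and 14% at 20.0 min, a change within the scatter of 2 percentage points.

4. Reckoning. Interpolating on the logarithm of the initiator charge, I put green at 62.0% in chains, and I give teal the summer value of 72%. Dividing by the charges gives 6.20 for green and 2.30 for teal. I call this the floor length, the monomer in chains per initiator charged. It is a lower limit if one initiator begins one chain or none, which I assume. In powers of ten, the initiator ratio is worth 0.495, more than the 0.0649 that teal gains in chains. On this reckoning green leads by 0.431 in powers of ten, beyond the margin of 0.0414.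

The forecast says green, with 6.2 (4.5 to 9) for green and 2.3 (1.8 to 3.5) for teal, “Assuming one chain per initiator, which is a guess”.

The flask gives green, with 8.43 for green and 3.61 for teal.

    free monomer + initiator → living end + monomer in chains (k = 0.0390 /M/s)
    free monomer + living end → monomer in chains + living end, rate k2*[living end]*[free monomer] (k = 0.200 /M/s)
    protic impurity + free monomer → quenched substrate (k = 0.0390 /M/s)
    initiator → spent initiator A (k = 0.00820 /s)
    2 living end → dead end B (k = 0.220 /M/s)

At the end of teal, 0% of the initiator is left and spent initiator A stands at 0.0918 M, so the share that began chains, the initiator efficiency, is 0.633. The floor length divided by that share gives 3.63. The neighbouring flask is teal with 0.60 M of protic impurity, and it ends with 48.3% in chains, a floor length of 1.55. Its spent initiator A is 0.115 M, a share of 0.538, so I reckon 2.88. That neighbouring flask gives an average length of 2.87.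

The earlier runs and the new flask stem from a simulated flask for an exercise.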